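**Retrosynthetic overview**

1. The last bond made is C14'–C15' (Stille coupling): the ε-half is the C19 tetraenyl iodide 17, the epoxy half the C21 pentaenylstannane 32.
2. The route rests on the methyl-branched trisubstituted E-alkenes of the chain: C19' on C9' of C9'=C10', and likewise C20' on C13' of C13'=C14'. Each methyl is added to a terminal alkyne carbon by syn methylalumination.
3. Key step: the ε-enyne 4 takes up CH3 at C9' (bond C9'–C19'), and the resulting alkenyl metal is joined to bromoenyne 10 (bond C10'–C11'). Desilylation and a second methylalumination with iodinolysis then give 17.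
4. The stannane 32 comes from (5R,6S)-5,6-epoxyretinal 28, built from epoxy aldehyde 21 by two C5 Horner–Wadsworth–Emmons/DIBAL cycles; the Lewis-acidic aluminium chemistry is kept on the epoxide-free ε-half.
5. Ring order: ring A (ε-ring C1'–C6', with C6' from resolved α-ionone) and ring B (C1–C6) are bought as carbocycles; the only ring formed is the oxirane C5–O–C6, closed in step 9.

Key step: step 5

Assumption: (R)-α-ionone is taken from the commercial racemate by preparative chromatography on a chiral phase (counted as step 1); atoms are named by carotenoid numbering, with primed locants for the ε-half.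

**Route**

Step 1
Reactants: 1 α-ionone (racemic)
Product: 2 (R)-α-ionone, (3E)-4-[(1R)-2,6,6-trimethylcyclohex-2-en-1-yl]but-3-en-2-one
Conditions: preparative SFC, amylose tris(3,5-dimethylphenylcarbamate) phase, CO2/iPrOH
Reagents that add atoms: none
Why: Resolution by chiral-phase chromatography separates the enantiomers without any reaction at C6'; the (R) enantiomer, known to be the dextrorotatory one, is collected.

Step 2
Reactants: 2 (R)-α-ionone
Product: 4 (6R)-6-[(1E)-but-1-en-3-yn-1-yl]-1,5,5-trimethylcyclohex-1-ene, via enol phosphate 3 (not isolated)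
Conditions: LiN(iPr)2 (commercial solution, 1.05 equiv), THF, −78 °C; ClP(O)(OEt)2, −78 °C → rt; then into LiN(iPr)2 (2.3 equiv), THF, −78 → 0 °C; aq NH4Cl
Reagents that add atoms: none
Why: Negishi's methyl ketone to terminal alkyne protocol: kinetic deprotonation at the methyl group and O-phosphorylation give dienyl phosphate 3, then LDA removes a terminal vinylic hydrogen and phosphate leaves; the alkyne is held as its acetylide, which disfavours a second deprotonation at C6'.

Step 3
Reactants: 5 acetylene; 6 iodine monobromide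
Product: 7 (E)-1-bromo-2-iodoethene
Conditions: HC≡CH (gas), IBr, 48% aq HBr, 0 °C
Reagents that add atoms: iodine monobromide (compound 6), IBr
Why: Electrophilic anti addition of I–Br across the alkyne through a bridged iodonium ion should give the E dihaloethene.

Step 4
Reactants: 8 trimethylsilylacetylene; 7 (E)-1-bromo-2-iodoethene
Product: 10 (E)-(4-bromobut-3-en-1-yn-1-yl)trimethylsilane, via alkynylzinc bromide 9 (not isolated)
Conditions: 8, nBuLi, THF, −78 °C; ZnBr2, → 0 °C; 7, Pd(PPh3)4 (2 mol%), THF, 0 °C → rt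
Reagents that add atoms: none
Why: Negishi alkynyl–alkenyl coupling: zerovalent palladium inserts into C–I much faster than into C–Br, so only the iodide is replaced and the E geometry is retained.

Step 5
Reactants: 4 the ε-enyne; 11 trimethylaluminium; 10 the bromoenyne
Product: 14 trimethyl{(3E,5E,7E)-6-methyl-8-[(1R)-2,6,6-trimethylcyclohex-2-en-1-yl]octa-3,5,7-trien-1-yn-1-yl}silane, via alkenylalane 12 (not isolated), via alkenylzinc chloride 13 (not isolated)
Conditions: AlMe3 (2 equiv), Cp2ZrCl2 (1 equiv), ClCH2CH2Cl, rt; volatiles removed in vacuo; THF, ZnCl2 (1 equiv); 10, Pd(PPh3)4 (5 mol%), THF/DMF, rt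
Reagents that add atoms: trimethylaluminium (compound 11), C[Al](C)C
Why: Cp2ZrCl2 and AlMe3 form a methylzirconocene cation paired with a chloroaluminate, which adds its Zr–CH3 bond syn across C9'≡C10' of 4 with CH3 (C19') on the internal carbon and the metal on the terminal carbon; exchange with aluminium gives the (E)-alkenylalane 12 and returns the zirconium catalyst. ZnCl2 then takes over the alkenyl group (13), zerovalent palladium inserts into the C–Br bond of 10, and transmetalation followed by reductive elimination joins C10' to C11' with retention at both sp2 carbons. The closest known reaction type is the zirconium-catalysed carboalumination of terminal alkynes (Negishi methylalumination) combined with palladium-catalysed alkenyl–alkenyl Negishi coupling, as practised on the enyne derived from β-ionone. No ring is closed and no new stereocenter is formed; what is set is the E geometry of C9'=C10', controlled by the syn addition, and the E geometry of C11'=C12', inherited from 10. The step needs regioselective syn carbometalation of the alkyne alone, which the terminal alkyne and the inertness of the C7'=C8' and ring C4'=C5' alkenes secure, and it needs C6' to stay untouched, which the aprotic, non-basic medium secures. Excess AlMe3 is stripped off before the coupling so that methyl transfer to 10 cannot compete.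

Step 6
Reactants: 14 the trienyne silane
Product: 15 (6R)-1,5,5-trimethyl-6-[(1E,3E,5E)-3-methylocta-1,3,5-trien-7-yn-1-yl]cyclohex-1-ene
Conditions: K2CO3 (0.2 equiv), MeOH/THF, rt, dark
Reagents that add atoms: none
Why: Methoxide-induced protodesilylation of the alkynylsilane; the base is far too weak to deprotonate C6'.

Step 7
Reactants: 15 the terminal trienyne; 11 trimethylaluminium
Product: 17 (6R)-6-[(1E,3E,5E,7E)-8-iodo-3,7-dimethylocta-1,3,5,7-tetraen-1-yl]-1,5,5-trimethylcyclohex-1-ene, via alkenylalane 16 (not isolated)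
Conditions: AlMe3 (2 equiv), Cp2ZrCl2 (1 equiv), ClCH2CH2Cl, rt; then I2, THF, −30 → 0 °C; aq Na2S2O3; dark
Reagents that add atoms: trimethylaluminium (compound 11), C[Al](C)C; iodine, II
Why: A second Negishi methylalumination places C20' on C13' by syn addition, and iodinolysis of the C–Al bond proceeds with retention to give the E iodide at C14'.

Step 8
Reactants: 18 β-cyclocitral
Product: 19 β-cyclogeraniol, (2,6,6-trimethylcyclohex-1-en-1-yl)methanol
Conditions: NaBH4, MeOH, 0 °C
Reagents that add atoms: none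
Why: Borohydride 1,2-reduction of the hindered enal gives the allylic alcohol needed for directed epoxidation.

Step 9
Reactants: 19 β-cyclogeraniol
Product: 20 [(1R,6R)-2,2,6-trimethyl-7-oxabicyclo[4.1.0]heptan-1-yl]methanol
Conditions: Ti(OiPr)4 (1 equiv), D-(−)-diethyl tartrate (1.2 equiv), tBuOOH (2 equiv), 4 Å MS, CH2Cl2, −20 °C
Reagents that add atoms: tert-butyl hydroperoxide, CC(C)(C)OO
Why: Sharpless asymmetric epoxidation: the titanium–D-(−)-tartrate complex (the reagent enantiomer that turns geraniol into its 2R,3R epoxide) delivers oxygen to the matching face of C5=C6, setting C5 (R) and C6 together as the cis oxirane.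

Step 10
Reactants: 20 the epoxy alcohol
Product: 21 (1S,6R)-2,2,6-trimethyl-7-oxabicyclo[4.1.0]heptane-1-carbaldehyde
Conditions: (nPr4N)(RuO4) (5 mol%), N-methylmorpholine N-oxide (1.5 equiv), 4 Å MS, CH2Cl2, rt
Reagents that add atoms: none
Why: Ley–Griffith oxidation is neutral and tolerates the oxirane; the aldehyde has no α-hydrogen, so C6 cannot epimerise.

Step 11
Reactants: 21 the epoxy aldehyde; 22 diethyl (3-cyano-2-methylprop-2-en-1-yl)phosphonate (E/Z mixture)
Product: 23 (2E,4E)-3-methyl-5-[(1S,6R)-2,2,6-trimethyl-7-oxabicyclo[4.1.0]heptan-1-yl]penta-2,4-dienenitrile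
Conditions: 22, NaH, THF, 0 °C; then 21, 0 °C → rt
Reagents that add atoms: none
Why: Horner–Wadsworth–Emmons olefination with the delocalised C5 phosphonate anion should form C7=C8 as the E alkene and mainly the E C9=C10 isomer; the minor 9Z isomer is to be removed by chromatography.

Step 12
Reactants: 23 the C15 nitrile
Product: 25 (2E,4E)-3-methyl-5-[(1S,6R)-2,2,6-trimethyl-7-oxabicyclo[4.1.0]heptan-1-yl]penta-2,4-dienal, via aluminoimine 24 (not isolated)
Conditions: iBu2AlH (1.3 equiv), toluene, −78 °C; then sat. aq KNaC4H4O6, 0 °C → rt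
Reagents that add atoms: water, O
Why: DIBAL-H reduction of a nitrile stops at the N-aluminoimine at low temperature, and neutral hydrolysis gives the aldehyde without opening the acid-labile oxirane.

Step 13
Reactants: 25 the C15 aldehyde; 22 the C5 phosphonate
Product: 26 (2E,4E,6E,8E)-3,7-dimethyl-9-[(1S,6R)-2,2,6-trimethyl-7-oxabicyclo[4.1.0]heptan-1-yl]nona-2,4,6,8-tetraenenitrile
Conditions: 22, NaH, THF, 0 °C; then 25, 0 °C → rt, dark
Reagents that add atoms: none
Why: A second Horner–Wadsworth–Emmons olefination should form C11=C12 as the E alkene and mainly the E C13=C14 isomer, the 13Z isomer being separable.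

Step 14
Reactants: 26 the C20 nitrile
Product: 28 (5R,6S)-5,6-epoxy-5,6-dihydroretinal, (2E,4E,6E,8E)-3,7-dimethyl-9-[(1S,6R)-2,2,6-trimethyl-7-oxabicyclo[4.1.0]heptan-1-yl]nona-2,4,6,8-tetraenal, via aluminoimine 27 (not isolated)
Conditions: iBu2AlH (1.3 equiv), toluene, −78 °C; then sat. aq KNaC4H4O6, 0 °C → rt, dark
Reagents that add atoms: water, O
Why: The same DIBAL-H nitrile-to-aldehyde reduction as in step 12, through the N-aluminoimine.

Step 15
Reactants: 29 dibromomethane; 30 tributyltin chloride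
Product: 31 tributyl(dibromomethyl)stannane
Conditions: 29, LiN(iPr)2 (commercial solution), THF, −90 °C; then Bu3SnCl, −90 °C → rt
Reagents that add atoms: none
Why: Deprotonation of CH2Br2 gives dibromomethyllithium, which is stable at this temperature and is stannylated by nucleophilic substitution at tin.

Step 16
Reactants: 28 the epoxyretinal; 31 tributyl(dibromomethyl)stannane
Product: 32 tributyl{(1E,3E,5E,7E,9E)-4,8-dimethyl-10-[(1S,6R)-2,2,6-trimethyl-7-oxabicyclo[4.1.0]heptan-1-yl]deca-1,3,5,7,9-pentaen-1-yl}stannane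
Conditions: 31 (2 equiv), CrCl2 (8 equiv), LiI (4 equiv), DMF/THF, rt, dark; chromatography on Et3N-deactivated silica
Reagents that add atoms: none
Why: Takai-type chromium-mediated stannyl olefination (Hodgson's reagent): the geminal dichromium species from 31 adds to the aldehyde and eliminates to the E alkenylstannane, forming C15=C15'.

Step 17
Reactants: 17 the C19 iodide; 32 the C21 stannane
Product: 33 (5R,6S,6'R)-5,6-epoxy-5,6-dihydro-β,ε-carotene (target)
Conditions: Pd2(dba)3 (5 mol%), AsPh3 (40 mol%), NMP, rt, dark, argon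
Reagents that add atoms: none
Why: Stille coupling under neutral conditions with the arsine ligand that speeds transmetalation; C14'–C15' forms with retention at both alkenes, and neither the oxirane nor C6' is exposed to acid or base.

**Compound list**

1 | α-ionone (racemic) | CC1=CCCC(C)(C)C1/C=C/C(C)=O | starting material
2 | (R)-α-ionone | CC1=CCCC(C)(C)[C@H]1/C=C/C(C)=O | intermediate
3 | diethyl (3E)-4-[(1R)-2,6,6-trimethylcyclohex-2-en-1-yl]buta-1,3-dien-2-yl phosphate | CC1=CCCC(C)(C)[C@H]1/C=C/C(=C)OP(=O)(OCC)OCC | intermediate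
4 | (6R)-6-[(1E)-but-1-en-3-yn-1-yl]-1,5,5-trimethylcyclohex-1-ene | CC1=CCCC(C)(C)[C@H]1/C=C/C#C | intermediate
5 | acetylene | C#C | starting material
6 | iodine monobromide | IBr | starting material
7 | (E)-1-bromo-2-iodoethene | Br/C=C/I | intermediate
8 | trimethylsilylacetylene | C#C[Si](C)(C)C | starting material
9 | (trimethylsilylethynyl)zinc bromide | C[Si](C)(C)C#C[Zn]Br | intermediate
10 | (E)-(4-bromobut-3-en-1-yn-1-yl)trimethylsilane | Br/C=C/C#C[Si](C)(C)C | intermediate
11 | trimethylaluminium | C[Al](C)C | starting material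
12 | dimethyl{(1E,3E)-2-methyl-4-[(1R)-2,6,6-trimethylcyclohex-2-en-1-yl]buta-1,3-dien-1-yl}alane | CC1=CCCC(C)(C)[C@H]1/C=C/C(C)=C/[Al](C)C | intermediate
13 | {(1E,3E)-2-methyl-4-[(1R)-2,6,6-trimethylcyclohex-2-en-1-yl]buta-1,3-dien-1-yl}zinc chloride | CC1=CCCC(C)(C)[C@H]1/C=C/C(C)=C/[Zn]Cl | intermediate
14 | trimethyl{(3E,5E,7E)-6-methyl-8-[(1R)-2,6,6-trimethylcyclohex-2-en-1-yl]octa-3,5,7-trien-1-yn-1-yl}silane | CC1=CCCC(C)(C)[C@H]1/C=C/C(C)=C/C=C/C#C[Si](C)(C)C | intermediate
15 | (6R)-1,5,5-trimethyl-6-[(1E,3E,5E)-3-methylocta-1,3,5-trien-7-yn-1-yl]cyclohex-1-ene | CC1=CCCC(C)(C)[C@H]1/C=C/C(C)=C/C=C/C#C | intermediate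
16 | {(1E,3E,5E,7E)-2,6-dimethyl-8-[(1R)-2,6,6-trimethylcyclohex-2-en-1-yl]octa-1,3,5,7-tetraen-1-yl}dimethylalane | CC1=CCCC(C)(C)[C@H]1/C=C/C(C)=C/C=C/C(C)=C/[Al](C)C | intermediate
17 | (6R)-6-[(1E,3E,5E,7E)-8-iodo-3,7-dimethylocta-1,3,5,7-tetraen-1-yl]-1,5,5-trimethylcyclohex-1-ene | CC1=CCCC(C)(C)[C@H]1/C=C/C(C)=C/C=C/C(C)=C/I | intermediate
18 | β-cyclocitral | CC1=C(C=O)C(C)(C)CCC1 | starting material
19 | β-cyclogeraniol | CC1=C(CO)C(C)(C)CCC1 | intermediate
20 | [(1R,6R)-2,2,6-trimethyl-7-oxabicyclo[4.1.0]heptan-1-yl]methanol | OC[C@@]12O[C@]1(C)CCCC2(C)C | intermediate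
21 | (1S,6R)-2,2,6-trimethyl-7-oxabicyclo[4.1.0]heptane-1-carbaldehyde | O=C[C@@]12O[C@]1(C)CCCC2(C)C | intermediate
22 | diethyl (3-cyano-2-methylprop-2-en-1-yl)phosphonate (E/Z mixture) | CCOP(=O)(OCC)CC(C)=CC#N | starting material
23 | (2E,4E)-3-methyl-5-[(1S,6R)-2,2,6-trimethyl-7-oxabicyclo[4.1.0]heptan-1-yl]penta-2,4-dienenitrile | N#C/C=C(C)/C=C/[C@@]12O[C@]1(C)CCCC2(C)C | intermediate
24 | N-(diisobutylalumino)imine of aldehyde 25 | CC(C)C[Al](CC(C)C)N=C/C=C(C)/C=C/[C@@]12O[C@]1(C)CCCC2(C)C | intermediate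
25 | (2E,4E)-3-methyl-5-[(1S,6R)-2,2,6-trimethyl-7-oxabicyclo[4.1.0]heptan-1-yl]penta-2,4-dienal | O=C/C=C(C)/C=C/[C@@]12O[C@]1(C)CCCC2(C)C | intermediate
26 | (2E,4E,6E,8E)-3,7-dimethyl-9-[(1S,6R)-2,2,6-trimethyl-7-oxabicyclo[4.1.0]heptan-1-yl]nona-2,4,6,8-tetraenenitrile | N#C/C=C(C)/C=C/C=C(C)/C=C/[C@@]12O[C@]1(C)CCCC2(C)C | intermediate
27 | N-(diisobutylalumino)imine of aldehyde 28 | CC(C)C[Al](CC(C)C)N=C/C=C(C)/C=C/C=C(C)/C=C/[C@@]12O[C@]1(C)CCCC2(C)C | intermediate
28 | (5R,6S)-5,6-epoxy-5,6-dihydroretinal | O=C/C=C(C)/C=C/C=C(C)/C=C/[C@@]12O[C@]1(C)CCCC2(C)C | intermediate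
29 | dibromomethane | BrCBr | starting material
30 | tributyltin chloride | CCCC[Sn](Cl)(CCCC)CCCC | starting material
31 | tributyl(dibromomethyl)stannane | CCCC[Sn](CCCC)(CCCC)C(Br)Br | intermediate
32 | tributyl{(1E,3E,5E,7E,9E)-4,8-dimethyl-10-[(1S,6R)-2,2,6-trimethyl-7-oxabicyclo[4.1.0]heptan-1-yl]deca-1,3,5,7,9-pentaen-1-yl}stannane | CCCC[Sn](CCCC)(CCCC)/C=C/C=C(C)/C=C/C=C(C)/C=C/[C@@]12O[C@]1(C)CCCC2(C)C | intermediate
33 | (5R,6S,6'R)-5,6-epoxy-5,6-dihydro-β,ε-carotene | CC1=CCCC(C)(C)[C@H]1/C=C/C(C)=C/C=C/C(C)=C/C=C/C=C(C)/C=C/C=C(C)/C=C/[C@@]12O[C@]1(C)CCCC2(C)C | target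

**Step count**

Total: 17 steps. Longest linear sequence: 9 steps (18 → 33 through steps 8, 9, 10, 11, 12, 13, 14, 16 and 17).

**Steps most likely to fail**

Step 16. The chromium salts are Lewis acidic and may trigger rearrangement of the allylic C5–O–C6 oxirane to the 5,8-furanoid; the olefination may also give incomplete E selectivity, and the pentaenylstannane may lose tin on purification. The fallback sets out from 28 and avoids both chromium and tin. Lithiated trimethylsilyldiazomethane (Me3SiCHN2, nBuLi, THF, −78 °C → rt; Colvin rearrangement) should convert the aldehyde into the terminal pentaenyne (1S,6R)-1-[(1E,3E,5E,7E)-3,7-dimethyldeca-1,3,5,7-tetraen-9-yn-1-yl]-2,2,6-trimethyl-7-oxabicyclo[4.1.0]heptane F1. Hydroboration with pinacolborane catalysed by Cp2Zr(H)Cl (CH2Cl2, rt) should then give the E alkenyl pinacolboronate F2 by syn anti-Markovnikov addition. Suzuki–Miyaura coupling of F2 with iodide 17 (Pd(PPh3)4, aq TlOH, THF, rt, dark) forms C14'–C15' and comes back to the route at 33.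

Step 17. Transmetalation from tin may be slow relative to homocoupling of the stannane, E/Z scrambling of the long polyenes, or loss of the iodide. The fallback replaces the cross-coupling by a Wittig union at C15=C15'; it sets out from 15 and 28. Trienyne 15 is methylaluminated as in step 7 to alane 16, which is converted with nBuLi into the lithium aluminate F3 and trapped with paraformaldehyde (THF, rt) to give (2E,4E,6E,8E)-3,7-dimethyl-9-[(1R)-2,6,6-trimethylcyclohex-2-en-1-yl]nona-2,4,6,8-tetraen-1-ol F4. Treatment with PPh3·HBr in MeOH at rt should give the allylic triphenylphosphonium bromide F5. Wittig reaction of F5 with 28 (NaOMe, MeOH/CH2Cl2, 0 °C → rt) should give the carotenoid as a mixture at the central alkene, which is converted into the all-E form by heating in heptane; the route is rejoined at 33.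

Step 2. Excess LDA may remove the doubly allylic C6'–H (or the γ-hydrogen of the ketone before phosphorylation), eroding the configuration at C6'. The fallback sets out from 2 and builds the alkyne without an amide base in excess. Haloform cleavage (aq NaOCl, dioxane, 0–10 °C, then acid) should give (2E)-3-[(1R)-2,6,6-trimethylcyclohex-2-en-1-yl]prop-2-enoic acid F6, whose enantiopurity can be upgraded, if needed, by crystallising a salt with a chiral amine. Reduction with LiAlH4 (Et2O, 0 °C) gives the allylic alcohol F7, and MnO2 (CH2Cl2, rt) gives the enal F8. Colvin homologation of F8 with lithiated trimethylsilyldiazomethane (THF, −78 °C → rt) comes back to the route at 4.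

**Further compounds**

F1 | step 16 | (1S,6R)-1-[(1E,3E,5E,7E)-3,7-dimethyldeca-1,3,5,7-tetraen-9-yn-1-yl]-2,2,6-trimethyl-7-oxabicyclo[4.1.0]heptane | C#C/C=C(C)/C=C/C=C(C)/C=C/[C@@]12O[C@]1(C)CCCC2(C)C
F2 | step 16 | 2-{(1E,3E,5E,7E,9E)-4,8-dimethyl-10-[(1S,6R)-2,2,6-trimethyl-7-oxabicyclo[4.1.0]heptan-1-yl]deca-1,3,5,7,9-pentaen-1-yl}-4,4,5,5-tetramethyl-1,3,2-dioxaborolane | CC1(C)OB(OC1(C)C)/C=C/C=C(C)/C=C/C=C(C)/C=C/[C@@]12O[C@]1(C)CCCC2(C)C
F3 | step 17 | lithium butyl{(1E,3E,5E,7E)-2,6-dimethyl-8-[(1R)-2,6,6-trimethylcyclohex-2-en-1-yl]octa-1,3,5,7-tetraen-1-yl}dimethylaluminate (not isolated) | CC1=CCCC(C)(C)[C@H]1/C=C/C(C)=C/C=C/C(C)=C/[Al-](C)(C)CCCC.[Li+]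
F4 | step 17 | (2E,4E,6E,8E)-3,7-dimethyl-9-[(1R)-2,6,6-trimethylcyclohex-2-en-1-yl]nona-2,4,6,8-tetraen-1-ol | CC1=CCCC(C)(C)[C@H]1/C=C/C(C)=C/C=C/C(C)=C/CO
F5 | step 17 | {(2E,4E,6E,8E)-3,7-dimethyl-9-[(1R)-2,6,6-trimethylcyclohex-2-en-1-yl]nona-2,4,6,8-tetraen-1-yl}triphenylphosphonium bromide | CC1=CCCC(C)(C)[C@H]1/C=C/C(C)=C/C=C/C(C)=C/C[P+](c2ccccc2)(c2ccccc2)c2ccccc2.[Br-]
F6 | step 2 | (2E)-3-[(1R)-2,6,6-trimethylcyclohex-2-en-1-yl]prop-2-enoic acid | CC1=CCCC(C)(C)[C@H]1/C=C/C(=O)O
F7 | step 2 | (2E)-3-[(1R)-2,6,6-trimethylcyclohex-2-en-1-yl]prop-2-en-1-ol | CC1=CCCC(C)(C)[C@H]1/C=C/CO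
F8 | step 2 | (2E)-3-[(1R)-2,6,6-trimethylcyclohex-2-en-1-yl]prop-2-enal | CC1=CCCC(C)(C)[C@H]1/C=C/C=O
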